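Time first: take one early stretch of the clock, from 2.7 min to 8.2 min, in each run. You asked for a quick number, and your hunch is that the rate follows the charge one for one. In your terms, that is one time constant at each charge.

| setting | Monday's | Friday's | Sunday's | Saturday's |
|---|---|---|---|---|
| starting material | 120 mM | 60.0 mM | 360 mM | 120 mM |
| time |  |  |  | 190 min |

- Monday's run (time / min: [target] / mM): 2.7: 1.1; 8.2: 6.0; 16: 12.1; 25: 19.6; 35: 28.4; 47: 37.7; 61: 45.9; 75: 50.5
- Friday's run (time / min: [target] / mM): 2.7: 1.4; 8.2: 4.2; 16: 6.9; 25: 11.3; 35: 14.3; 47: 17.3; 61: 19.9; 75: 21.3
- Sunday's run (time / min: [target] / mM): 2.7: 3.2; 8.2: 11.3; 16: 29.5; 25: 57.6; 35: 102.0; 47: 163.2; 61: 214.7; 75: 227.2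

(scatter of a reading: 0.4 mM)

- Overall: starting material -> target.
- Constant volume, constant temperature.
- What is held in complexes is read along with the free species.
- An order is taken over about fifteen percent of the charge, up and down.

- reaction order in [starting material] at the outset, round the charge of the Monday's run, defined at two percent of the starting material turned into target (one fixed amount of target, the same in the runs compared)
- target in the Saturday's run at 190 min, as a share of the starting material charged

Friday's and Sunday's runs span the widest ratio of charges, with Monday's between them. Here are their slopes over that stretch:

Friday: (4.2 mM − 1.4 mM) / (8.2 min − 2.7 min) = 0.509 mM min⁻¹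

Sunday: (11.3 mM − 3.2 mM) / (8.2 min − 2.7 min) = 1.47 mM min⁻¹

The rate rises 2.89 times, less than the 6.00 times of the charge. So your hunch fails on these two runs. Now go to logarithms:

0.461 / 0.778 = 0.593

That is the log slope, the logarithm of the rate ratio over the logarithm of the charge ratio. It is a reading of an order across these two charges, taken over one stretch of the clock and not at one amount of target, and it is my number for the order asked. The scatter of Friday's readings puts about 0.113 on it.

Saturday's charge equals Monday's. Monday's last reading, at 75 min, is 42.1 % of that charge, and I would commit to a little above that.

The forecast says 0.5 and 46 %. Its order is below mine, and it calls that order “poorly fixed because the early points are noisy”.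

    2 starting material ⇌ substrate dimer, settled at all times (42.70 M⁻¹)
    starting material → target (0.01968 min⁻¹)
    starting material → decomposed substrate (0.05412 min⁻¹)
    starting material + target → 2 target (1.062 M⁻¹ min⁻¹)

The flask gives an order of 0.63, and 43.3 % of the charge as target in Saturday's run at 190 min. Monday's run, where two percent of its charge has turned, makes target at 0.68 mM min⁻¹. Sunday's charge is 3.00 times Monday's, and the log slope raises that ratio to the power 0.593, so Monday's rate scales to an estimate of 1.31 mM min⁻¹ for Sunday's run. At that same amount of target, Sunday's run makes it at 1.3 mM min⁻¹.

The earlier runs and the new flask are simulated for an exercise; the scatter is artificial.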